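After about 12.0 h, both runs at 0.23 M of substrate stop rising: Saturday's reads 23.0%, then 22.6% at 15.0 h, and Monday's reads 33.5%, then 32.3%.

| flask | substrate | reagent | remark | time |
|---|---|---|---|---|
| Saturday's | 0.23 M | 0.74 equiv | run made earlier |  |
| Monday's | 0.23 M | 1.7 equiv | run made earlier |  |
| Wednesday's | 0.12 M | 1.1 equiv | run made earlier |  |
| flask | 0.23 M | 1.10 equiv |  | 25 h |

| run | time / h | target / % |
|---|---|---|
| Saturday's | 4.00 | 11.8 |
| Saturday's | 5.00 | 14.6 |
| Saturday's | 6.00 | 16.9 |
| Saturday's | 8.00 | 19.4 |
| Saturday's | 12.0 | 23.0 |
| Saturday's | 15.0 | 22.6 |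
| Monday's | 4.00 | 20.2 |
| Monday's | 5.00 | 23.6 |
| Monday's | 6.00 | 27.9 |
| Monday's | 8.00 | 30.7 |
| Monday's | 12.0 | 33.5 |
| Monday's | 15.0 | 32.3 |
| Wednesday's | 4.00 | 11.3 |
| Wednesday's | 5.00 | 15.4 |
| Wednesday's | 8.00 | 22.8 |
| Wednesday's | 10.0 | 24.7 |
| Wednesday's | 15.0 | 26.7 |

(standard deviation of a reading: 0.5 percentage points)

- what was read earlier has a scatter of 0.5 percentage points, one standard deviation

1. when, up to 25 h, the flask holds most target
2. the amount of target, in percent of the substrate charged, at that time

How much does reagent buy? Monday's charge is 2.30 times Saturday's, but its highest reading is 1.46 times Saturday's. So between these two runs the highest reading does not follow the reagent in proportion.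

What does each charge allow? We assume one reagent takes one substrate. Saturday's reagent, the limiting reagent, then lets 0.74 equiv of the substrate react, and its reading over that gives 31.1%. This is the peak share, the highest target read over the part of the substrate that the smaller charge lets react. Monday's 1.7 equiv covers the substrate, so its peak share is its reading, 33.5%, which is 1.08 times Saturday's.

What does our flask get? Its 1.10 equiv also covers the substrate, so we expect a peak between 31.1% and 33.5%. Both runs at this concentration have their highest reading at 12.0 h, so we expect it near that time.

The forecast gives 27.5% at 13 h, lower than our range, and adds: “The peak is flat, so its time is poorly defined”.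

The flask gives 30.1% at 14.1 h.

    substrate + reagent → intermediate + released group (k = 2.73 M⁻¹ h⁻¹)
    intermediate ⇌ target (K = 1.50, k = 0.116 h⁻¹)
    intermediate ⇌ isomer of the product (K = 2.33, k = 0.0525 h⁻¹)
    intermediate → side product (k = 0.0521 h⁻¹)
    target → over-reaction product (k = 1.72 × 10⁻⁵ h⁻¹)

The flask's peak lies below our range, a little below Saturday's share. Now take the neighbouring flask with 0.280 equiv of reagent, its other charges as in the recipe. Its reagent is the smaller charge again, so with Saturday's share we reckon 8.71% of target. That flask's best is 9.18%. At 25.0 h its reagent stands at 0%, and 72% of its substrate is left.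

The numbers in the tables are calculated with made-up constants, noise included.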